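**Plan**

- Retrosynthesis: the Z-styryl group is taken back to a C4 alkyne (phenyl–alkyne bond by Sonogashira coupling, the outer alkyne carbon from a C4 aldehyde, itself a masked dimethyl acetal). The benzene ring is then cut at C3a–C4, the diketone at C4–C5, the enol ether at O1–C7a, and the chain at C3–C3a and at C5–CH2 of the prenyl group.
- Enabling feature: in the oxolane ring O1–C2–C3–C3a–C7a, the enol-ether carbon C7a, the methine C7 and the carbonyl carbon C6 stand in the 1,3-dioxygenated relationship of a β-diketone. The open chain C3a–C7a–C7–C6–C5–C4 therefore only has to be joined end to end (C3a to C4) to become the benzene ring.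
- Forward: a chiral epoxide (steps 1–4) and a prenylated β-diketone (step 5) are joined (step 6). The oxolane ring closes first (step 7), the chain is completed by acylation (step 8), the benzene ring closes second (step 9), and the C4 side chain is finished last (steps 10–13).
- Stereochemistry: C2 comes from methyl (S)-glycerate acetonide and no bond to this carbon is broken at any stage. The Z-alkene comes from syn semi-hydrogenation of the alkyne.

Key step: step 9

Remark: the benzofuran numbering of the target (O1, C2, C3, C3a, C4 to C7, C7a) is used for the matching atoms of the open-chain intermediates; the enolisable carbon between the two ketones of the benzannulation precursor and the transient centres of the aldol intermediate are left without a configuration.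

**Route**

Step 1
Reactants: 1 methyl (S)-2,2-dimethyl-1,3-dioxolane-4-carboxylate
Product: 2 2-[(S)-2,2-dimethyl-1,3-dioxolan-4-yl]propan-2-ol
Conditions: MeMgBr (3 equiv), THF, 0 °C to rt; aq. NH4Cl
Reagents that add atoms: methylmagnesium bromide, C[Mg]Br
Why: Double Grignard addition to the ester gives the tertiary carbinol, and the stereocentre is kept because carbonyl addition outruns enolisation of the α-alkoxy ester.

Step 2
Reactants: 2 2-[(S)-2,2-dimethyl-1,3-dioxolan-4-yl]propan-2-ol
Product: 3 (S)-3-methylbutane-1,2,3-triol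
Conditions: Dowex 50WX8 (H+ form), H2O–THF, 50 °C
Reagents that add atoms: none
Why: Acid-catalysed acetal hydrolysis frees the 1,2-diol without touching the stereocentre, and the resin is filtered off so that the water-soluble triol needs no extraction.

Step 3
Reactants: 3 (S)-3-methylbutane-1,2,3-triol
Product: 5 (S)-2-(oxiran-2-yl)propan-2-ol, via primary tosylate 4 (not isolated)
Conditions: TsCl (1.05 equiv), Et3N, Bu2SnO (2 mol%), MeCN, 0 °C; then K2CO3, MeOH, 0 °C
Reagents that add atoms: none
Why: Tin-acetal-directed sulfonylation picks the primary hydroxyl and the secondary alkoxide then closes the epoxide by intramolecular Williamson etherification (3-exo-tet) at the primary carbon, so the C–O bond of the stereocentre is never broken and S is retained.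

Step 4
Reactants: 5 (S)-2-(oxiran-2-yl)propan-2-ol
Product: 6 (S)-tert-butyldimethyl{[2-(oxiran-2-yl)propan-2-yl]oxy}silane
Conditions: TBSOTf (1.2 equiv), 2,6-lutidine, CH2Cl2, −78 to 0 °C
Reagents that add atoms: tert-butyldimethylsilyl trifluoromethanesulfonate, CC(C)(C)[Si](C)(C)OS(=O)(=O)C(F)(F)F
Why: Silyl triflate silylation of the hindered tertiary alcohol is fast enough at low temperature to leave the epoxide alone, and the bulky tert-butyldimethylsilyl group is chosen because it should not migrate to the neighbouring secondary alkoxide formed in step 6.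

Step 5
Reactants: 7 pentane-2,4-dione; 8 1-bromo-3-methylbut-2-ene
Product: 9 8-methylnon-7-ene-2,4-dione
Conditions: LiN(iPr)2 (2.1 equiv), THF, −78 to 0 °C; then 8, −78 to 0 °C; aq. NH4Cl
Reagents that add atoms: none
Why: Alkylation of the β-diketone dianion takes place at the terminal, more basic carbanion by SN2 displacement on the allylic bromide, leaving the central diketonate untouched.

Step 6
Reactants: 9 8-methylnon-7-ene-2,4-dione; 6 (S)-tert-butyldimethyl{[2-(oxiran-2-yl)propan-2-yl]oxy}silane
Product: 10 (S)-12-(tert-butyldimethylsilyloxy)-11-hydroxy-2,12-dimethyltridec-2-ene-6,8-dione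
Conditions: LiN(iPr)2 (2.2 equiv), THF, 0 °C; then 6, 0 °C to rt; aq. NH4Cl
Reagents that add atoms: none
Why: The second deprotonation of the unsymmetrical diketone goes to the methyl terminus, and this carbanion opens the epoxide by SN2 attack at its unsubstituted CH2 (dianion epoxide opening), so the carbinol carbon keeps the S configuration of 6.

Step 7
Reactants: 10 (S)-12-(tert-butyldimethylsilyloxy)-11-hydroxy-2,12-dimethyltridec-2-ene-6,8-dione
Product: 11 (S,E)-1-{5-[2-(tert-butyldimethylsilyloxy)propan-2-yl]oxolan-2-ylidene}-6-methylhept-5-en-2-one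
Conditions: PPTS (10 mol%), 4 Å molecular sieves, toluene, 50 °C
Reagents that add atoms: none
Why: Acid-catalysed cyclodehydration (5-exo hemiketal formation at the nearer ketone, then loss of water) gives the exocyclic enol ether conjugated with the remaining ketone, and the E isomer, with the acyl group on the side of the ring CH2, is the thermodynamic one under these equilibrating conditions.

Step 8
Reactants: 11 (S,E)-1-{5-[2-(tert-butyldimethylsilyloxy)propan-2-yl]oxolan-2-ylidene}-6-methylhept-5-en-2-one; 12 methyl 2,2-dimethoxyacetate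
Product: 13 (E)-5-{(S)-5-[2-(tert-butyldimethylsilyloxy)propan-2-yl]oxolan-2-ylidene}-1,1-dimethoxy-3-(3-methylbut-2-en-1-yl)pentane-2,4-dione
Conditions: LiN(SiMe3)2 (2.2 equiv), THF, −78 °C; then 12 (1.3 equiv), −78 to −30 °C; aq. NH4Cl
Reagents that add atoms: none
Why: Kinetic deprotonation of the vinylogous ester at the α′-methylene (C5) followed by crossed Claisen condensation with the activated, practically non-enolisable ester builds the C4–C5 bond, and deprotonation of the product diketone by the second equivalent of base makes the acylation irreversible.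

Step 9
Reactants: 13 (E)-5-{(S)-5-[2-(tert-butyldimethylsilyloxy)propan-2-yl]oxolan-2-ylidene}-1,1-dimethoxy-3-(3-methylbut-2-en-1-yl)pentane-2,4-dione
Product: 15 (S)-2-[2-(tert-butyldimethylsilyloxy)propan-2-yl]-4-(dimethoxymethyl)-5-(3-methylbut-2-en-1-yl)-2,3-dihydro-1-benzofuran-6-ol, via aldol adduct 14 (not isolated)
Conditions: KOtBu (2.0 equiv), tBuOH–THF (1:1), 0 to 60 °C; then aq. NH4Cl, 0 °C
Reagents that add atoms: none
Why: Proposed new method: tert-butoxide first forms the C5 diketonate, which is the resting state, and tert-butanol shuttles protons so that this anion stays in equilibrium with a small share of the isomeric C3a dienolate (γ-deprotonation through the C7a=C7 enol ether of the C6 ketone), in which the C4 carbonyl is a free ketone made strongly electrophilic by its two α-methoxy groups; the dienolate adds to C4, aldol adduct 14 loses water by E1cB through its C5 enolate and the resulting cyclohexadienone tautomerises to the phenoxide, an irreversible sink that draws the unfavourable pre-equilibria forward (a Curtin–Hammett situation). The closest known reaction types are the base-mediated aldol aromatisation of open-chain 2,4,6-triketones to 5-substituted resorcinols and the γ-deprotonation and γ-substitution of 2-alkylidene oxolanes, and what is new is their combination on a triketone whose third carbonyl is locked as a cyclic enol ether. The benzene ring closes by a 6-(enolendo)-exo-trig aldol addition that makes the C3a–C4 bond, and the aromatic sextet is completed by dehydration and enol-to-phenol tautomerism. No stereocentre is created, and C2, which is neither acidic nor part of the reacting π system, is carried through with its S configuration. The step needs site selectivity for C3a attacking C4: it is secured by the E geometry of the alkylidene oxolane, which places C3a and the acyl chain on the same side of C7a=C7 (the Z isomer can reach the E form through the same dienolate), by the six-membered transition state, and by O1 being bound to C7a already, which rules out the 4-pyranone closure that takes over in free triketones.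

Step 10
Reactants: 15 (S)-2-[2-(tert-butyldimethylsilyloxy)propan-2-yl]-4-(dimethoxymethyl)-5-(3-methylbut-2-en-1-yl)-2,3-dihydro-1-benzofuran-6-ol
Product: 17 (S)-6-hydroxy-2-(2-hydroxypropan-2-yl)-5-(3-methylbut-2-en-1-yl)-2,3-dihydro-1-benzofuran-4-carbaldehyde, via silyl ether aldehyde 16 (not isolated)
Conditions: HF (48% aq), MeCN, 0 °C to rt
Reagents that add atoms: water, O
Why: Acid-catalysed hydrolysis of the electron-rich aryl dimethyl acetal is fast and the same medium then cleaves the tertiary silyl ether (fluoride-assisted desilylation), under conditions mild enough not to cyclise the ortho-prenyl phenol.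

Step 11
Reactants: 17 (S)-6-hydroxy-2-(2-hydroxypropan-2-yl)-5-(3-methylbut-2-en-1-yl)-2,3-dihydro-1-benzofuran-4-carbaldehyde
Product: 18 (S)-4-ethynyl-2-(2-hydroxypropan-2-yl)-5-(3-methylbut-2-en-1-yl)-2,3-dihydro-1-benzofuran-6-ol
Conditions: dimethyl (1-diazo-2-oxopropyl)phosphonate (1.5 equiv), K2CO3 (3 equiv), MeOH, 0 °C to rt
Reagents that add atoms: dimethyl (1-diazo-2-oxopropyl)phosphonate, CC(=O)C(=[N+]=[N-])P(=O)(OC)OC
Why: Seyferth–Gilbert homologation in its Ohira–Bestmann form converts the non-enolisable aryl aldehyde into the terminal alkyne under carbonate in methanol, which tolerates the free phenol and the tertiary alcohol.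

Step 12
Reactants: 18 (S)-4-ethynyl-2-(2-hydroxypropan-2-yl)-5-(3-methylbut-2-en-1-yl)-2,3-dihydro-1-benzofuran-6-ol; 19 iodobenzene
Product: 20 (S)-2-(2-hydroxypropan-2-yl)-5-(3-methylbut-2-en-1-yl)-4-(phenylethynyl)-2,3-dihydro-1-benzofuran-6-ol
Conditions: Pd(PPh3)2Cl2 (3 mol%), CuI (5 mol%), Et3N, THF, rt, degassed
Reagents that add atoms: none
Why: Sonogashira coupling of the terminal alkyne with the aryl iodide proceeds at room temperature and needs no protection of the phenol, which sits meta to the alkyne and cannot cyclise onto it.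

Step 13
Reactants: 20 (S)-2-(2-hydroxypropan-2-yl)-5-(3-methylbut-2-en-1-yl)-4-(phenylethynyl)-2,3-dihydro-1-benzofuran-6-ol
Product: 21 (S,Z)-2-(2-hydroxypropan-2-yl)-5-(3-methylbut-2-en-1-yl)-4-(2-phenylethenyl)-2,3-dihydro-1-benzofuran-6-ol
Conditions: H2 (1 atm), Pd/CaCO3 poisoned with Pb(OAc)2, quinoline, EtOAc, rt, stopped after 1 equiv H2
Reagents that add atoms: none
Why: Semi-hydrogenation on the lead-poisoned palladium surface delivers both hydrogens to the same face of the alkyne and so gives the Z-alkene, while the trisubstituted prenyl double bond is reduced far more slowly.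

**Compound list**

1 | methyl (S)-2,2-dimethyl-1,3-dioxolane-4-carboxylate | C1[C@@H](C(=O)OC)OC(C)(C)O1 | starting material
2 | 2-[(S)-2,2-dimethyl-1,3-dioxolan-4-yl]propan-2-ol | C1[C@@H](C(C)(C)O)OC(C)(C)O1 | intermediate
3 | (S)-3-methylbutane-1,2,3-triol | OC[C@H](O)C(C)(C)O | intermediate
4 | (S)-2,3-dihydroxy-3-methylbutyl 4-methylbenzenesulfonate | Cc1ccc(cc1)S(=O)(=O)OC[C@H](O)C(C)(C)O | intermediate
5 | (S)-2-(oxiran-2-yl)propan-2-ol | C1[C@@H](C(C)(C)O)O1 | intermediate
6 | (S)-tert-butyldimethyl{[2-(oxiran-2-yl)propan-2-yl]oxy}silane | CC(C)(C)[Si](C)(C)OC(C)(C)[C@@H]1CO1 | intermediate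
7 | pentane-2,4-dione | CC(=O)CC(C)=O | starting material
8 | 1-bromo-3-methylbut-2-ene | CC(C)=CCBr | starting material
9 | 8-methylnon-7-ene-2,4-dione | CC(=O)CC(=O)CCC=C(C)C | intermediate
10 | (S)-12-(tert-butyldimethylsilyloxy)-11-hydroxy-2,12-dimethyltridec-2-ene-6,8-dione | CC(C)=CCCC(=O)CC(=O)CC[C@H](O)C(C)(C)O[Si](C)(C)C(C)(C)C | intermediate
11 | (S,E)-1-{5-[2-(tert-butyldimethylsilyloxy)propan-2-yl]oxolan-2-ylidene}-6-methylhept-5-en-2-one | CC(C)=CCCC(=O)/C=C1\CC[C@@H](C(C)(C)O[Si](C)(C)C(C)(C)C)O1 | intermediate
12 | methyl 2,2-dimethoxyacetate | COC(OC)C(=O)OC | starting material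
13 | (E)-5-{(S)-5-[2-(tert-butyldimethylsilyloxy)propan-2-yl]oxolan-2-ylidene}-1,1-dimethoxy-3-(3-methylbut-2-en-1-yl)pentane-2,4-dione | COC(OC)C(=O)C(CC=C(C)C)C(=O)/C=C1\CC[C@@H](C(C)(C)O[Si](C)(C)C(C)(C)C)O1 | intermediate
14 | (2S)-2-[2-(tert-butyldimethylsilyloxy)propan-2-yl]-4-(dimethoxymethyl)-4-hydroxy-5-(3-methylbut-2-en-1-yl)-3,3a,4,5-tetrahydro-1-benzofuran-6(2H)-one | COC(OC)C1(O)C(CC=C(C)C)C(=O)C=C2O[C@@H](CC21)C(C)(C)O[Si](C)(C)C(C)(C)C | intermediate
15 | (S)-2-[2-(tert-butyldimethylsilyloxy)propan-2-yl]-4-(dimethoxymethyl)-5-(3-methylbut-2-en-1-yl)-2,3-dihydro-1-benzofuran-6-ol | CC(C)=CCc1c(O)cc2c(c1C(OC)OC)C[C@@H](C(C)(C)O[Si](C)(C)C(C)(C)C)O2 | intermediate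
16 | (S)-2-[2-(tert-butyldimethylsilyloxy)propan-2-yl]-6-hydroxy-5-(3-methylbut-2-en-1-yl)-2,3-dihydro-1-benzofuran-4-carbaldehyde | CC(C)=CCc1c(O)cc2c(c1C=O)C[C@@H](C(C)(C)O[Si](C)(C)C(C)(C)C)O2 | intermediate
17 | (S)-6-hydroxy-2-(2-hydroxypropan-2-yl)-5-(3-methylbut-2-en-1-yl)-2,3-dihydro-1-benzofuran-4-carbaldehyde | CC(C)=CCc1c(O)cc2c(c1C=O)C[C@@H](C(C)(C)O)O2 | intermediate
18 | (S)-4-ethynyl-2-(2-hydroxypropan-2-yl)-5-(3-methylbut-2-en-1-yl)-2,3-dihydro-1-benzofuran-6-ol | CC(C)=CCc1c(O)cc2c(c1C#C)C[C@@H](C(C)(C)O)O2 | intermediate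
19 | iodobenzene | Ic1ccccc1 | starting material
20 | (S)-2-(2-hydroxypropan-2-yl)-5-(3-methylbut-2-en-1-yl)-4-(phenylethynyl)-2,3-dihydro-1-benzofuran-6-ol | CC(C)=CCc1c(O)cc2c(c1C#Cc1ccccc1)C[C@@H](C(C)(C)O)O2 | intermediate
21 | (S,Z)-2-(2-hydroxypropan-2-yl)-5-(3-methylbut-2-en-1-yl)-4-(2-phenylethenyl)-2,3-dihydro-1-benzofuran-6-ol (CNP0181338.1) | CC(C)=CCc1c(O)cc2c(c1/C=C\c1ccccc1)C[C@@H](C(C)(C)O)O2 | target

**Step count**

Total steps: 13. Longest linear sequence: 12 (steps 1–4 and 6–13); step 5 is a one-step side branch.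

**Steps most likely to fail**

1. Step 9 (new method). The C5 diketonate may simply persist, because the share of C3a dienolate is too small or because ring closure is too slow while C4 is tied up in the enolate. The enolate oxygen may instead add to C7a and open the oxolane towards a 4-pyranone, or the dimethoxyacetyl group may be lost by retro-Claisen cleavage.
Fallback, using known reaction types only, setting out from 11 and returning at 15: the ring would be closed one oxidation level lower, where no 1,3-diketone exists and the electrophile is a neutral enone. The kinetic lithium enolate of 11 (LiN(iPr)2, THF, −78 °C) would be added to anhydrous 2,2-dimethoxyacetaldehyde to give the aldol adduct (E)-1-{(S)-5-[2-(tert-butyldimethylsilyloxy)propan-2-yl]oxolan-2-ylidene}-4-hydroxy-5,5-dimethoxy-3-(3-methylbut-2-en-1-yl)pentan-2-one F1. Mesylation (MsCl, Et3N) should give (E)-5-{(S)-5-[2-(tert-butyldimethylsilyloxy)propan-2-yl]oxolan-2-ylidene}-1,1-dimethoxy-3-(3-methylbut-2-en-1-yl)-4-oxopentan-2-yl methanesulfonate F2, which DBU would eliminate to the cross-conjugated dienone (E)-1-{(S)-5-[2-(tert-butyldimethylsilyloxy)propan-2-yl]oxolan-2-ylidene}-5,5-dimethoxy-3-(3-methylbut-2-en-1-yl)pent-3-en-2-one F3. KOtBu in THF would then remove a proton from C3a, and the dienolate should add to C4 of the enone in an intramolecular Michael addition (6-endo-trig) to give the bicyclic vinylogous ester (2S)-2-[2-(tert-butyldimethylsilyloxy)propan-2-yl]-4-(dimethoxymethyl)-5-(3-methylbut-2-en-1-yl)-3,3a,4,5-tetrahydro-1-benzofuran-6(2H)-one F4. Dehydrogenation of this cyclohexenone enol ether with DDQ in dioxane would give the phenol 15.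

2. Step 6. The second deprotonation may go partly to the methylene instead of the methyl terminus, and opening of an epoxide that sits next to a quaternary carbon may be slow enough for proton exchange and self-condensation of the dianion to compete.
Fallback, setting out from 7 and 6 and returning at 11: the symmetrical dianion of 7 (LiN(iPr)2, used in excess) has only one kind of terminus and would open 6 to (S)-8-(tert-butyldimethylsilyloxy)-7-hydroxy-8-methylnonane-2,4-dione F5. Cyclodehydration with PPTS as in step 7 should give (S,E)-1-{5-[2-(tert-butyldimethylsilyloxy)propan-2-yl]oxolan-2-ylidene}propan-2-one F6. Kinetic α′-lithiation of its methyl group (LiN(iPr)2, THF, −78 °C) and alkylation with 8 would then give 11.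

3. Step 13. Hydrogenation of the hindered, di-ortho-substituted alkyne may be slow, so that over-reduction of the new alkene, reduction of the prenyl double bond and Z-to-E isomerisation on the catalyst surface compete.
Fallback, setting out from 17 and returning at 21: Stork–Zhao olefination of the aldehyde with (iodomethyl)triphenylphosphonium iodide and NaN(SiMe3)2 (in excess, to allow for the phenol) in THF at −78 °C should give the Z-vinyl iodide (S,Z)-2-(2-hydroxypropan-2-yl)-4-(2-iodoethenyl)-5-(3-methylbut-2-en-1-yl)-2,3-dihydro-1-benzofuran-6-ol F7. Suzuki–Miyaura coupling with phenylboronic acid (Pd(PPh3)4, aq. K2CO3, THF, rt) proceeds with retention of alkene geometry and would give 21 without any hydrogenation.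

**Further compounds**

F1 | step 9 | (E)-1-{(S)-5-[2-(tert-butyldimethylsilyloxy)propan-2-yl]oxolan-2-ylidene}-4-hydroxy-5,5-dimethoxy-3-(3-methylbut-2-en-1-yl)pentan-2-one | COC(OC)C(O)C(CC=C(C)C)C(=O)/C=C1\CC[C@@H](C(C)(C)O[Si](C)(C)C(C)(C)C)O1
F2 | step 9 | (E)-5-{(S)-5-[2-(tert-butyldimethylsilyloxy)propan-2-yl]oxolan-2-ylidene}-1,1-dimethoxy-3-(3-methylbut-2-en-1-yl)-4-oxopentan-2-yl methanesulfonate | COC(OC)C(OS(C)(=O)=O)C(CC=C(C)C)C(=O)/C=C1\CC[C@@H](C(C)(C)O[Si](C)(C)C(C)(C)C)O1
F3 | step 9 | (E)-1-{(S)-5-[2-(tert-butyldimethylsilyloxy)propan-2-yl]oxolan-2-ylidene}-5,5-dimethoxy-3-(3-methylbut-2-en-1-yl)pent-3-en-2-one | COC(OC)C=C(CC=C(C)C)C(=O)/C=C1\CC[C@@H](C(C)(C)O[Si](C)(C)C(C)(C)C)O1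
F4 | step 9 | (2S)-2-[2-(tert-butyldimethylsilyloxy)propan-2-yl]-4-(dimethoxymethyl)-5-(3-methylbut-2-en-1-yl)-3,3a,4,5-tetrahydro-1-benzofuran-6(2H)-one | COC(OC)C1C(CC=C(C)C)C(=O)C=C2O[C@@H](CC21)C(C)(C)O[Si](C)(C)C(C)(C)C
F5 | step 6 | (S)-8-(tert-butyldimethylsilyloxy)-7-hydroxy-8-methylnonane-2,4-dione | CC(=O)CC(=O)CC[C@H](O)C(C)(C)O[Si](C)(C)C(C)(C)C
F6 | step 6 | (S,E)-1-{5-[2-(tert-butyldimethylsilyloxy)propan-2-yl]oxolan-2-ylidene}propan-2-one | CC(=O)/C=C1\CC[C@@H](C(C)(C)O[Si](C)(C)C(C)(C)C)O1
F7 | step 13 | (S,Z)-2-(2-hydroxypropan-2-yl)-4-(2-iodoethenyl)-5-(3-methylbut-2-en-1-yl)-2,3-dihydro-1-benzofuran-6-ol | CC(C)=CCc1c(O)cc2c(c1/C=C\I)C[C@@H](C(C)(C)O)O2
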